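**Retrosynthetic overview** (prenyl = 3-methylbut-2-en-1-yl)

- The strategy rests on the C3–C4 bond of ring C. It joins the benzylic stereocentre C3, which carries ring B, to the aroyl carbon C4 on ring A. Both carbons are electrophiles in their natural halide forms (secondary benzylic chloride, acid chloride), so they are joined last by a reductive like-polarity coupling that closes ring C and sets C3.
- The coupling precursor 15 holds both chlorides on one chain through the O1–C2 ether. It comes from hydroxy acid 14 by double deoxychlorination, and 14 comes from keto ether 11 by reduction, saponification and acetylation of the phenols.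
- Keto ether 11 is the Williamson union of ring A phenol 5 with ring B bromoketone 10. Each prenyl group is put on an aryl bromide by Stille coupling.
- Rings A and B are bought. Ring C is the only ring formed (step 11). The two aryl acetates are removed last under near-neutral conditions.

Key step: step 11

Assumption: the sense of induction of the bis(oxazoline) ligand in the tethered closure cannot be assigned in advance, so the ligand enantiomer is chosen, after a first run, to deliver (S)-16; stannane 4 and bromophenol 6 are taken as catalogue compounds.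

**Route**

Step 1
Reactants: 1 methyl 2,4-dihydroxybenzoate
Product: 2 methyl 5-bromo-2,4-dihydroxybenzoate
Conditions: Br2 (1.0 equiv), AcOH, 15–20 °C
Reagents that add atoms: bromine, BrBr
Why: Electrophilic aromatic bromination should go to C5, which is para to the C2 hydroxyl and ortho to the C4 hydroxyl and less hindered than C3 between the two hydroxyls, and one equivalent of bromine limits dibromination.

Step 2
Reactants: 2 methyl 5-bromo-2,4-dihydroxybenzoate
Product: 3 methyl 5-bromo-2-hydroxy-4-(pivaloyloxy)benzoate
Conditions: pivaloyl chloride (1.05 equiv), Et3N (1.2 equiv), CH2Cl2, 0 °C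
Reagents that add atoms: pivaloyl chloride, CC(C)(C)C(Cl)=O
Why: O-acylation should select the free and more acidic C4 hydroxyl, because the C2 hydroxyl is held in a hydrogen bond to the ester carbonyl.

Step 3
Reactants: 3 methyl 5-bromo-2-hydroxy-4-(pivaloyloxy)benzoate; 4 tributyl(3-methylbut-2-en-1-yl)stannane
Product: 5 methyl 2-hydroxy-5-prenyl-4-(pivaloyloxy)benzoate
Conditions: Pd(PPh3)4 (5 mol %), DMF, 95 °C, degassed
Reagents that add atoms: none
Why: Stille coupling under neutral conditions spares the pivalate and the methyl ester; zerovalent palladium inserts into C5–Br and the prenyl(aryl)palladium should eliminate reductively at the unsubstituted allyl terminus to give the linear prenyl arene.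

Step 4
Reactants: 6 1-(3-bromo-4-hydroxyphenyl)ethan-1-one
Product: 7 4-acetyl-2-bromophenyl pivalate
Conditions: pivaloyl chloride (1.1 equiv), Et3N (1.3 equiv), DMAP (cat.), CH2Cl2, 0 °C to rt
Reagents that add atoms: pivaloyl chloride, CC(C)(C)C(Cl)=O
Why: Simple O-acylation of the only hydroxyl gives a hindered aryl ester that should withstand the coupling, enolisation, alkylation and hydride steps that follow.

Step 5
Reactants: 7 4-acetyl-2-bromophenyl pivalate; 4 tributyl(3-methylbut-2-en-1-yl)stannane
Product: 8 4-acetyl-2-prenylphenyl pivalate
Conditions: Pd(PPh3)4 (5 mol %), DMF, 90 °C, degassed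
Reagents that add atoms: none
Why: Stille coupling as in step 3, here on an aryl bromide activated by the para acetyl group, should give the linear prenyl arene with the ketone and the pivalate untouched.

Step 6
Reactants: 8 4-acetyl-2-prenylphenyl pivalate
Product: 10 4-(bromoacetyl)-2-prenylphenyl pivalate, via trimethylsilyl enol ether 9 (not isolated)
Conditions: LiN(SiMe3)2 (1.1 equiv), Me3SiCl (1.2 equiv), THF, −78 °C; then NBS (1.05 equiv), −78 to 0 °C
Reagents that add atoms: N-bromosuccinimide, O=C1CCC(=O)N1Br (chlorotrimethylsilane, C[Si](C)(C)Cl, adds silicon to 9 only)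
Why: Enol silylation followed by electrophilic bromination of the silyl enol ether should place bromine only on the acetyl carbon, since the enol ether is far more nucleophilic than the trisubstituted prenyl alkene at low temperature and the hindered pivalate resists the amide base at −78 °C.

Step 7
Reactants: 5 methyl 2-hydroxy-5-prenyl-4-(pivaloyloxy)benzoate; 10 4-(bromoacetyl)-2-prenylphenyl pivalate
Product: 11 methyl 2-{2-oxo-2-[4-(pivaloyloxy)-3-prenylphenyl]ethoxy}-4-(pivaloyloxy)-5-prenylbenzoate
Conditions: K2CO3 (1.5 equiv), acetone, 45 °C
Reagents that add atoms: none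
Why: Williamson ether synthesis (SN2 at the activated α-bromoketone) by the only free phenol of 5 should form the O1–C2 ether, and carbonate in acetone is too mild to drive the keto ester on to a benzofuranone or to cleave the pivalates.

Step 8
Reactants: 11 methyl 2-{2-oxo-2-[4-(pivaloyloxy)-3-prenylphenyl]ethoxy}-4-(pivaloyloxy)-5-prenylbenzoate
Product: 13 4-hydroxy-2-[2-hydroxy-2-(4-hydroxy-3-prenylphenyl)ethoxy]-5-prenylbenzoic acid (racemic), via pivalate-protected carbinol methyl ester 12 (not isolated)
Conditions: NaBH4, THF/MeOH, 0 °C; then LiOH (aq., 8 equiv), 55 °C; then 1 M HCl to pH 3, 0 °C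
Reagents that add atoms: lithium hydroxide in water, [Li+].[OH-] (one oxygen of the carboxyl group)
Why: Hydride reduction of the aryl ketone gives the racemic carbinol (its configuration is erased in step 11), and saponification in the same flask cleaves the methyl ester and both pivalates, so that any pivaloyl shift or lactonisation of the intermediate alkoxide is without consequence.

Step 9
Reactants: 13 4-hydroxy-2-[2-hydroxy-2-(4-hydroxy-3-prenylphenyl)ethoxy]-5-prenylbenzoic acid
Product: 14 4-acetoxy-2-[2-(4-acetoxy-3-prenylphenyl)-2-hydroxyethoxy]-5-prenylbenzoic acid (racemic)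
Conditions: NaOH (aq., 5 equiv), Ac2O (2.6 equiv), 0 °C, 15 min; then 1 M HCl to pH 3
Reagents that add atoms: acetic anhydride, CC(=O)OC(C)=O
Why: Schotten–Baumann-type acetylation in cold aqueous alkali should acylate only the two phenoxides, leaving the secondary alcohol, while any mixed anhydride at the carboxylate is hydrolysed on work-up.

Step 10
Reactants: 14 4-acetoxy-2-[2-(4-acetoxy-3-prenylphenyl)-2-hydroxyethoxy]-5-prenylbenzoic acid
Product: 15 4-acetoxy-2-[2-(4-acetoxy-3-prenylphenyl)-2-chloroethoxy]-5-prenylbenzoyl chloride (racemic)
Conditions: 1-chloro-N,N,2-trimethylprop-1-en-1-amine (2.5 equiv), CH2Cl2, 0 °C to rt, 14 added to the reagent; volatiles removed under high vacuum, crude used at once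
Reagents that add atoms: 1-chloro-N,N,2-trimethylprop-1-en-1-amine, CC(C)=C(Cl)N(C)C
Why: The α-chloroenamine turns a carboxylic acid into its chloride and a secondary alcohol into the alkyl chloride through acyloxy- and alkoxy-iminium chlorides (deoxychlorination) without setting HCl free, so the prenyl alkenes and aryl acetates should survive, and adding 14 to the excess reagent ties up the carbinol before the new acid chloride can acylate it.

Step 11
Reactants: 15 4-acetoxy-2-[2-(4-acetoxy-3-prenylphenyl)-2-chloroethoxy]-5-prenylbenzoyl chloride (racemic)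
Product: 16 (3S)-7-acetoxy-3-(4-acetoxy-3-prenylphenyl)-6-prenylchroman-4-one [(S)-7,4'-diacetoxy-6,3'-diprenylisoflavanone]
Conditions: NiCl2(dme) (15 mol %), 2,2'-isopropylidenebis(4-phenyl-2-oxazoline) (18 mol %, enantiomer chosen for the 3S product), Mn powder (3 equiv), 3 Å molecular sieves, DMA/THF 3:7, 20 °C, 15 added over 12 h by syringe pump (final 0.01 M)
Reagents that add atoms: none
Why: Proposed new method: zerovalent nickel, made from NiCl2(dme) and Mn, should insert first into the aroyl C–Cl bond; the acylnickel is then reduced by Mn to the monovalent state, abstracts chlorine from the tethered benzylic C–Cl of either enantiomer of 15, and recaptures the planar C3 radical to give a trivalent acyl(benzyl)nickel whose reductive elimination forms C3–C4. The closest known reaction type is the intermolecular nickel/bis(oxazoline)-catalysed enantioselective reductive coupling of acid chlorides with racemic secondary benzylic chlorides using Mn, and here the same events are asked to occur within one molecule. Ring C (O1, C2, C3, C4, C4a, C8a) closes when the C3 radical recombines with nickel at the acyl group, a seven-membered nickelacycle that contracts to the six-membered ketone on reductive elimination (formally a 6-exo closure at the acyl carbon). C3, the only stereocentre, is set under catalyst control by the chiral bis(oxazoline) on nickel during radical capture and reductive elimination, stereoconvergently from racemic 15. The step needs ring closure to outrun intermolecular coupling and homocoupling, which slow addition at 0.01 M should secure, and it needs C–C bond formation to outrun loss of the β-aryloxy group, which a C3 radical (unlike a C3 carbanion or organozinc) does not readily expel, while the faster oxidative addition of the acid chloride keeps a benzylnickel from forming first. Because the medium contains no base, C3 of the product should not epimerise through the enol, and the electron-poor acetate on ring B together with the β-aryloxy group should keep the benzylic C–Cl bond from solvolysing in DMA.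

Step 12
Reactants: 16 (3S)-7-acetoxy-3-(4-acetoxy-3-prenylphenyl)-6-prenylchroman-4-one
Product: 17 (3S)-7-hydroxy-3-(4-hydroxy-3-prenylphenyl)-6-prenylchroman-4-one (target)
Conditions: NH4OAc (8 equiv), MeOH/H2O 4:1, 20 °C
Reagents that add atoms: none
Why: Near-neutral ammonium acetate-mediated solvolysis (transesterification to methanol) should remove both aryl acetates, and since no strong base is present the C3 stereocentre α to the ketone should not epimerise.

**Compound list**

1 | methyl 2,4-dihydroxybenzoate | COC(=O)c1ccc(O)cc1O | starting material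
2 | methyl 5-bromo-2,4-dihydroxybenzoate | COC(=O)c1cc(Br)c(O)cc1O | intermediate
3 | methyl 5-bromo-2-hydroxy-4-(pivaloyloxy)benzoate | COC(=O)c1cc(Br)c(OC(=O)C(C)(C)C)cc1O | intermediate
4 | tributyl(3-methylbut-2-en-1-yl)stannane | CCCC[Sn](CCCC)(CCCC)CC=C(C)C | starting material
5 | methyl 2-hydroxy-5-(3-methylbut-2-en-1-yl)-4-(pivaloyloxy)benzoate | COC(=O)c1cc(CC=C(C)C)c(OC(=O)C(C)(C)C)cc1O | intermediate
6 | 1-(3-bromo-4-hydroxyphenyl)ethan-1-one | CC(=O)c1ccc(O)c(Br)c1 | starting material
7 | 4-acetyl-2-bromophenyl pivalate | CC(=O)c1ccc(OC(=O)C(C)(C)C)c(Br)c1 | intermediate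
8 | 4-acetyl-2-(3-methylbut-2-en-1-yl)phenyl pivalate | CC(=O)c1ccc(OC(=O)C(C)(C)C)c(CC=C(C)C)c1 | intermediate
9 | 2-(3-methylbut-2-en-1-yl)-4-[1-(trimethylsilyloxy)vinyl]phenyl pivalate | C=C(O[Si](C)(C)C)c1ccc(OC(=O)C(C)(C)C)c(CC=C(C)C)c1 | intermediate (not isolated)
10 | 4-(bromoacetyl)-2-(3-methylbut-2-en-1-yl)phenyl pivalate | O=C(CBr)c1ccc(OC(=O)C(C)(C)C)c(CC=C(C)C)c1 | intermediate
11 | methyl 2-{2-oxo-2-[4-(pivaloyloxy)-3-prenylphenyl]ethoxy}-4-(pivaloyloxy)-5-prenylbenzoate | COC(=O)c1cc(CC=C(C)C)c(OC(=O)C(C)(C)C)cc1OCC(=O)c1ccc(OC(=O)C(C)(C)C)c(CC=C(C)C)c1 | intermediate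
12 | methyl 2-{2-hydroxy-2-[4-(pivaloyloxy)-3-prenylphenyl]ethoxy}-4-(pivaloyloxy)-5-prenylbenzoate (racemic) | COC(=O)c1cc(CC=C(C)C)c(OC(=O)C(C)(C)C)cc1OCC(O)c1ccc(OC(=O)C(C)(C)C)c(CC=C(C)C)c1 | intermediate (not isolated)
13 | 4-hydroxy-2-[2-hydroxy-2-(4-hydroxy-3-prenylphenyl)ethoxy]-5-prenylbenzoic acid (racemic) | OC(=O)c1cc(CC=C(C)C)c(O)cc1OCC(O)c1ccc(O)c(CC=C(C)C)c1 | intermediate
14 | 4-acetoxy-2-[2-(4-acetoxy-3-prenylphenyl)-2-hydroxyethoxy]-5-prenylbenzoic acid (racemic) | OC(=O)c1cc(CC=C(C)C)c(OC(C)=O)cc1OCC(O)c1ccc(OC(C)=O)c(CC=C(C)C)c1 | intermediate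
15 | 4-acetoxy-2-[2-(4-acetoxy-3-prenylphenyl)-2-chloroethoxy]-5-prenylbenzoyl chloride (racemic) | CC(=O)Oc1ccc(C(Cl)COc2cc(OC(C)=O)c(CC=C(C)C)cc2C(Cl)=O)cc1CC=C(C)C | intermediate
16 | (3S)-7-acetoxy-3-(4-acetoxy-3-prenylphenyl)-6-prenylchroman-4-one | CC(C)=CCc1cc([C@H]2COc3cc(OC(C)=O)c(CC=C(C)C)cc3C2=O)ccc1OC(C)=O | intermediate
17 | (3S)-7-hydroxy-3-(4-hydroxy-3-prenylphenyl)-6-prenylchroman-4-one | CC(C)=CCc1cc([C@H]2COc3cc(O)c(CC=C(C)C)cc3C2=O)ccc1O | target

**Step count and risks**

Total steps: 12. Longest linear sequence: 9 steps (steps 1–3 then 7–12; the ring B branch, steps 4–6 then 7–12, is equally long).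

Steps most likely to fail:

1. Step 11 (proposed new method). What may go wrong: the chiral acylnickel may capture the C3 radical with poor facial selectivity, or C3 may epimerise by enolisation in DMA, so that 16 forms with low enantiomeric purity. The fallback moves stereocontrol from the coupling to a dynamic kinetic resolution, using known chemistry only. It sets out from 16 of low enantiomeric purity and comes back at 16, so it does not cover a failure of the ring closure itself. Asymmetric transfer hydrogenation with RuCl[(S,S)-TsDPEN](p-cymene) in HCO2H/Et3N (5:2) at 40 °C lets C3 equilibrate through the enol while one enantiomer of the ketone is reduced faster; this should give the cis-(3S,4S)-isoflavan-4-ol diacetate F1. Dess–Martin periodinane with NaHCO3 in CH2Cl2 at 0 °C then re-oxidises C4 without touching C3 and returns (S)-16. If the sense of reduction proves opposite, the (R,R)-catalyst is used.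

2. Step 10. What may go wrong: the newly formed acid chloride may acylate the still free carbinol (lactone or oligoester formation) before the carbinol is chlorinated, or the alkoxyiminium salt may eliminate. The fallback separates the two chlorinations by masking the acid; it sets out from 14 and comes back at 15. Allyl bromide and KHCO3 in DMF at rt should alkylate only the carboxylate and give the allyl ester F2. The same chloroenamine (1.3 equiv, CH2Cl2) converts its carbinol into the chloride, the chloro allyl ester F3. Pd(PPh3)4 (2 mol %) with PhSiH3 in CH2Cl2 at 0 °C removes the allyl group under neutral conditions, since zerovalent palladium ionises the allyl ester much faster than it inserts into the secondary benzylic chloride, and gives the chloro acid F4. One equivalent of the chloroenamine then gives 15.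

3. Step 12. What may go wrong: enolisation at C3 during acetate cleavage, with loss of enantiomeric purity, or incomplete cleavage of the more hindered ring A acetate. The fallback replaces chemical solvolysis by enzymatic alcoholysis; it sets out from 16 and comes back at 17. Immobilised Candida antarctica lipase B with butan-1-ol in tert-butyl methyl ether at 35 °C should transfer both acetyl groups to butanol at neutral pH without any base; no new compound is formed on the way (F0).

**Further compounds**

F1 | step 11 | (3S,4S)-7-acetoxy-3-(4-acetoxy-3-prenylphenyl)-6-prenylchroman-4-ol (cis) | CC(C)=CCc1cc([C@H]2COc3cc(OC(C)=O)c(CC=C(C)C)cc3[C@H]2O)ccc1OC(C)=O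
F2 | step 10 | allyl 4-acetoxy-2-[2-(4-acetoxy-3-prenylphenyl)-2-hydroxyethoxy]-5-prenylbenzoate (racemic) | C=CCOC(=O)c1cc(CC=C(C)C)c(OC(C)=O)cc1OCC(O)c1ccc(OC(C)=O)c(CC=C(C)C)c1
F3 | step 10 | allyl 4-acetoxy-2-[2-(4-acetoxy-3-prenylphenyl)-2-chloroethoxy]-5-prenylbenzoate (racemic) | C=CCOC(=O)c1cc(CC=C(C)C)c(OC(C)=O)cc1OCC(Cl)c1ccc(OC(C)=O)c(CC=C(C)C)c1
F4 | step 10 | 4-acetoxy-2-[2-(4-acetoxy-3-prenylphenyl)-2-chloroethoxy]-5-prenylbenzoic acid (racemic) | OC(=O)c1cc(CC=C(C)C)c(OC(C)=O)cc1OCC(Cl)c1ccc(OC(C)=O)c(CC=C(C)C)c1
F0 | step 12 | none | none
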